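**Retrosynthetic overview**

- The (E)-4-hydroxy-4-methylpent-2-enyl chain is cut last at its double bond: cross-metathesis of a 2-allyl chroman with 2-methylbut-3-en-2-ol.
- The benzene ring is made last, from another ring: the chroman ester goes back to methyl coumalate (a 2-pyrone that supplies C5–C8 and the CO2Me group and loses CO2) and a δ-lactone whose C=O and α-CH2 become C8a and C4a.
- The pyran ring is never closed by cyclisation: as the δ-lactone it comes from a cyclopentanone by Baeyer–Villiger ring expansion, with oxygen inserted between the carbonyl carbon and the quaternary carbon.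
- Both stereocentres come from one desymmetrising CBS reduction of achiral 2-allyl-2-methylcyclopentane-1,3-dione; ring order: cyclopentane (bought), then pyran (as lactone), then benzene.
- Enabling feature: in the pyran ring the fully substituted C2 is the atom bonded to O1, so in a cyclopentanone it is the α-carbon with the highest migratory aptitude and moves to oxygen with retention; the two atoms shared with the benzene ring (C8a, bearing O1 and para to the ester, and C4a) are a carboxyl carbon and its α-carbon in disguise.

Key step: step 3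

Remark: the dione, methyl coumalate and 2-methylbut-3-en-2-ol are taken as catalogue compounds; in the target (2R,3R) the acetoxy group and the C2 side chain are cis on the pyran ring, which is the relation that hydride delivery anti to the allyl group of the dione sets.

Step 1
Reactants: 1 2-methyl-2-(prop-2-en-1-yl)cyclopentane-1,3-dione
Product: 3 (2R,3R)-3-hydroxy-2-methyl-2-(prop-2-en-1-yl)cyclopentan-1-one, via catechol borate 2 (not isolated)
Conditions: (S)-Me-CBS (20 mol%), catecholborane (1.1 equiv), PhMe/CH2Cl2, −78 °C; then MeOH, aq. NaHCO3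
Reagents that add atoms: none
Why: Corey–Bakshi–Shibata reduction run as a desymmetrisation of the two enantiotopic carbonyl groups: with the (S)-oxazaborolidine the quaternary carbon acts as the large group and the new carbinol centre should be R, and because hydride is delivered anti to the larger allyl group the carbonyl that is reduced is the one that makes the quaternary centre R, with OH cis to allyl.

Step 2
Reactants: 3 (2R,3R)-3-hydroxy-2-methyl-2-(prop-2-en-1-yl)cyclopentan-1-one
Product: 4 (1R,2R)-2-methyl-3-oxo-2-(prop-2-en-1-yl)cyclopentyl acetate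
Conditions: Ac2O, pyridine, DMAP (cat.), CH2Cl2, 0 °C → rt
Reagents that add atoms: acetic anhydride, CC(=O)OC(C)=O
Why: DMAP-catalysed O-acetylation (nucleophilic acyl transfer) installs the acetate that the target carries and blocks both retro-aldol opening of the β-hydroxy ketone and later translactonisation; no stereocentre is touched.

Step 3
Reactants: 4 (1R,2R)-2-methyl-3-oxo-2-(prop-2-en-1-yl)cyclopentyl acetate
Product: 6 (2R,3R)-2-methyl-6-oxo-2-(prop-2-en-1-yl)oxan-3-yl acetate, via perketal adduct 5 (not isolated)
Conditions: (Me3SiO)2 (1.5 equiv), TMSOTf (20 mol%), CH2Cl2, −78 → −20 °C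
Reagents that add atoms: bis(trimethylsilyl) peroxide, C[Si](C)(C)OO[Si](C)(C)C
Why: TMSOTf silylates the ketone oxygen, bis(trimethylsilyl) peroxide adds to C3 to give the perketal 5, and the ring bond from this carbon to the quaternary carbon, antiperiplanar to the O–O bond, shifts to oxygen as hexamethyldisiloxane leaves. This is the Baeyer–Villiger oxidation in its silyl peroxide variant, a reaction type well known for 2,2-disubstituted cycloalkanones. No ring is closed by cyclisation: the five-membered carbocycle is enlarged by one atom through a 1,2-shift of a ring carbon from carbon to oxygen, and the six ring atoms of lactone 6 are those of the pyran ring of the target (lactone C=O = C8a, its α-CH2 = C4a). No new stereocentre remains (the perketal carbon returns to sp2), the migrating quaternary carbon keeps its configuration because the shift is suprafacial, and the acetoxy-bearing carbon is a spectator. The step needs regioselectivity (quaternary carbon versus the CH2 on the other side), secured by the much higher migratory aptitude of the fully substituted carbon, and chemoselectivity for the ketone over the terminal alkene, secured by the nucleophilic silyl peroxide, which unlike a peracid does not epoxidise; the acetate keeps the product from translactonising to the γ-lactone.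

Step 4
Reactants: 6 (2R,3R)-2-methyl-6-oxo-2-(prop-2-en-1-yl)oxan-3-yl acetate; 7 methyl 2-oxo-2H-pyran-5-carboxylate (methyl coumalate)
Product: 11 methyl (2R,3R)-3-(acetyloxy)-2-methyl-2-(prop-2-en-1-yl)-3,4-dihydro-2H-1-benzopyran-6-carboxylate, via silyl ketene acetal 8 (not isolated), via bicyclic cycloadduct 9 (not isolated), via dihydroarene 10 (not isolated)
Conditions: LiHMDS (1.1 equiv), TMSCl (1.3 equiv), THF, −78 °C; then 7 (1.2 equiv), PhMe, 80 °C; then PPTS (cat.), rt
Reagents that add atoms: none
Why: The δ-lactone, clearly more acidic than the acetate, is deprotonated and O-silylated in situ to ketene acetal 8, which enters an inverse-electron-demand Diels–Alder reaction with the 2-pyrone (its nucleophilic carbon to C6 of 7, so that the acetal carbon ends para to the ester), and cycloreversion with loss of CO2 followed by 1,2-elimination of silanol, the better nucleofuge whose loss leaves the better stabilised cation, should give the benzene ring with the ring oxygen kept and both stereocentres untouched.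

Step 5
Reactants: 11 methyl (2R,3R)-3-(acetyloxy)-2-methyl-2-(prop-2-en-1-yl)-3,4-dihydro-2H-1-benzopyran-6-carboxylate; 12 2-methylbut-3-en-2-ol
Product: 13 methyl (2R,3R)-3-(acetyloxy)-2-[(2E)-4-hydroxy-4-methylpent-2-en-1-yl]-2-methyl-3,4-dihydro-2H-1-benzopyran-6-carboxylate
Conditions: Hoveyda–Grubbs II (5 mol%), 12 (10 equiv), CH2Cl2, 40 °C
Reagents that add atoms: none
Why: Olefin cross-metathesis between the terminal allyl group and an excess of the tertiary allylic alcohol, a partner that hardly homodimerises and for steric reasons should give the E-alkene; acetate, ester and both stereocentres are not involved.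

**Compound list**

1 | 2-methyl-2-(prop-2-en-1-yl)cyclopentane-1,3-dione | C=CCC1(C)C(=O)CCC1=O | starting material
2 | (2R,3R)-3-(1,3,2-benzodioxaborol-2-yloxy)-2-methyl-2-(prop-2-en-1-yl)cyclopentan-1-one (catechol borate of 3, not isolated) | O=C1CC[C@@H](OB2Oc3ccccc3O2)[C@@]1(C)CC=C | intermediate
3 | (2R,3R)-3-hydroxy-2-methyl-2-(prop-2-en-1-yl)cyclopentan-1-one | O=C1CC[C@@H](O)[C@@]1(C)CC=C | intermediate
4 | (1R,2R)-2-methyl-3-oxo-2-(prop-2-en-1-yl)cyclopentyl acetate | O=C1CC[C@@H](OC(C)=O)[C@@]1(C)CC=C | intermediate
5 | (1R,2R)-2-methyl-2-(prop-2-en-1-yl)-3-[(trimethylsilyl)oxy]-3-[(trimethylsilyl)peroxy]cyclopentyl acetate (perketal adduct, C3 not defined, not isolated) | C[Si](C)(C)OOC1(O[Si](C)(C)C)CC[C@@H](OC(C)=O)[C@@]1(C)CC=C | intermediate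
6 | (2R,3R)-2-methyl-6-oxo-2-(prop-2-en-1-yl)oxan-3-yl acetate | O=C1CC[C@@H](OC(C)=O)[C@@](C)(CC=C)O1 | intermediate
7 | methyl 2-oxo-2H-pyran-5-carboxylate (methyl coumalate) | COC(=O)C1=COC(=O)C=C1 | starting material
8 | (2R,3R)-2-methyl-2-(prop-2-en-1-yl)-6-[(trimethylsilyl)oxy]-3,4-dihydro-2H-pyran-3-yl acetate (not isolated) | C[Si](C)(C)OC1=CC[C@@H](OC(C)=O)[C@@](C)(CC=C)O1 | intermediate
9 | [4+2] adduct of 8 across C3/C6 of 7: 3-oxo-2-oxabicyclo[2.2.2]oct-5-ene carrying CO2Me on the alkene, fused to the (2R,3R)-pyran ring, Me3SiO on the ring-fusion ketal carbon (new centres not defined, not isolated) | COC(=O)C1=CC2C(=O)OC1C1C[C@@H](OC(C)=O)[C@@](C)(CC=C)OC21O[Si](C)(C)C | intermediate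
10 | methyl (2R,3R)-3-(acetyloxy)-2-methyl-2-(prop-2-en-1-yl)-8a-[(trimethylsilyl)oxy]-3,4,4a,8a-tetrahydro-2H-1-benzopyran-6-carboxylate (C4a and C8a not defined, not isolated) | COC(=O)C1=CC2C[C@@H](OC(C)=O)[C@@](C)(CC=C)OC2(O[Si](C)(C)C)C=C1 | intermediate
11 | methyl (2R,3R)-3-(acetyloxy)-2-methyl-2-(prop-2-en-1-yl)-3,4-dihydro-2H-1-benzopyran-6-carboxylate | COC(=O)c1ccc2c(c1)C[C@@H](OC(C)=O)[C@@](C)(CC=C)O2 | intermediate
12 | 2-methylbut-3-en-2-ol | CC(C)(O)C=C | starting material
13 | methyl (2R,3R)-3-(acetyloxy)-2-[(2E)-4-hydroxy-4-methylpent-2-en-1-yl]-2-methyl-3,4-dihydro-2H-1-benzopyran-6-carboxylate | COC(=O)c1ccc2c(c1)C[C@@H](OC(C)=O)[C@@](C)(C/C=C/C(C)(C)O)O2 | target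

Total step count: 5. Longest linear sequence: 5 steps (1 to 13).

**Steps most likely to fail**

Step 4. The amide base may also deprotonate the acetate, or the lactone enolate may attack the neighbouring acetyl group before it is silylated, so that too little ketene acetal reaches the cycloaddition. The fallback carries the C3 oxygen as a silyl ether through the enolate chemistry; it sets out from 3 and comes back at 11. Compound 3 is silylated (TBSOTf, 2,6-lutidine, CH2Cl2, −78 °C) to (2R,3R)-3-[(tert-butyldimethylsilyl)oxy]-2-methyl-2-(prop-2-en-1-yl)cyclopentan-1-one F1. Ring expansion as in step 3 should give (5R,6R)-5-[(tert-butyldimethylsilyl)oxy]-6-methyl-6-(prop-2-en-1-yl)oxan-2-one F2. The sequence of step 4 with 7 should then give methyl (2R,3R)-3-[(tert-butyldimethylsilyl)oxy]-2-methyl-2-(prop-2-en-1-yl)-3,4-dihydro-2H-1-benzopyran-6-carboxylate F3. HF·pyridine in THF frees methyl (2R,3R)-3-hydroxy-2-methyl-2-(prop-2-en-1-yl)-3,4-dihydro-2H-1-benzopyran-6-carboxylate F4, which is acetylated (Ac2O, pyridine, DMAP) to 11.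

Step 1. Hydride delivery may discriminate poorly between the methyl face and the allyl face of the dione, and a second reduction to the diol may set in. The fallback replaces desymmetrisation by resolution; it sets out from 1 and comes back at 4, so that step 2 is not needed. Reduction with NaBH4 (0.3 equiv, MeOH/CH2Cl2, −78 °C) and chromatography should give racemic (2R*,3R*)-3-hydroxy-2-methyl-2-(prop-2-en-1-yl)cyclopentan-1-one F5. A lipase (Burkholderia cepacia lipase, vinyl acetate, MTBE, 30 °C) should acetylate the (3R)-alcohol, as expected for a secondary carbinol whose larger flank is the quaternary carbon, and so give 4 directly, separable from the unreacted (2S,3S)-alcohol.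

Step 3. Addition of the silyl peroxide to a carbonyl group flanked by a quaternary carbon may be too slow, and the peracids that would force the oxidation also epoxidise the allyl group. The fallback masks the alkene during a peracid oxidation; it sets out from 4 and comes back at 6. Bromine (CH2Cl2, −78 °C) gives (1R,2R)-2-(2,3-dibromopropyl)-2-methyl-3-oxocyclopentyl acetate F6 as both epimers at the CHBr carbon. mCPBA (CH2Cl2, rt) should give (2R,3R)-2-(2,3-dibromopropyl)-2-methyl-6-oxooxan-3-yl acetate F7, and zinc dust (AcOH/Et2O, 0 °C) restores the allyl group to give 6.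

**Further compounds**

F1 | step 4 | (2R,3R)-3-[(tert-butyldimethylsilyl)oxy]-2-methyl-2-(prop-2-en-1-yl)cyclopentan-1-one | O=C1CC[C@@H](O[Si](C)(C)C(C)(C)C)[C@@]1(C)CC=C
F2 | step 4 | (5R,6R)-5-[(tert-butyldimethylsilyl)oxy]-6-methyl-6-(prop-2-en-1-yl)oxan-2-one | O=C1CC[C@@H](O[Si](C)(C)C(C)(C)C)[C@@](C)(CC=C)O1
F3 | step 4 | methyl (2R,3R)-3-[(tert-butyldimethylsilyl)oxy]-2-methyl-2-(prop-2-en-1-yl)-3,4-dihydro-2H-1-benzopyran-6-carboxylate | COC(=O)c1ccc2c(c1)C[C@@H](O[Si](C)(C)C(C)(C)C)[C@@](C)(CC=C)O2
F4 | step 4 | methyl (2R,3R)-3-hydroxy-2-methyl-2-(prop-2-en-1-yl)-3,4-dihydro-2H-1-benzopyran-6-carboxylate | COC(=O)c1ccc2c(c1)C[C@@H](O)[C@@](C)(CC=C)O2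
F5 | step 1 | racemic (2R*,3R*)-3-hydroxy-2-methyl-2-(prop-2-en-1-yl)cyclopentan-1-one | O=C1CC[C@@H](O)[C@@]1(C)CC=C.O=C1CC[C@H](O)[C@]1(C)CC=C
F6 | step 3 | (1R,2R)-2-(2,3-dibromopropyl)-2-methyl-3-oxocyclopentyl acetate (both epimers at CHBr) | O=C1CC[C@@H](OC(C)=O)[C@@]1(C)CC(Br)CBr
F7 | step 3 | (2R,3R)-2-(2,3-dibromopropyl)-2-methyl-6-oxooxan-3-yl acetate (both epimers at CHBr) | O=C1CC[C@@H](OC(C)=O)[C@@](C)(CC(Br)CBr)O1
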